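3 questions stand on this flask, and I follow one molecule of carrier through it.

starting material 10 mM; salt in the second phase 9.50 mM; capture agent 0.500 mM; spent carrier 100 µM; time 20 min; volume of the second phase over the first 0.50

1. the product and crystals together standing at 20 min, as a percentage of the starting material charged
2. the change that raises the amount of product and crystals together at 20 min, in percent of the starting material charged most ("none" if none brings more than 2 percentage points) (Saturday's / Tuesday's / Sunday's / none)
3. amount of product and crystals together at 20 min, in percent of the starting material charged, after Tuesday's

- for product the crystals are counted in
- in the second phase: salt in the second phase, spent salt in the second phase; everything else is in the first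
- charges count per volume of the first phase; a concentration in a rate is the amount of a species over the volume of its own phase; every rate counts per litre of the first phase
- as a solid, counted per litre of solution: crystals
- run time (flask): 20 min

- Saturday's: doubling the amount of salt in the second phase, all else as stated
- Tuesday's: doubling the solubility in step 1, all else as stated
- Sunday's: doubling the dissolution coefficient of step 1, all else as stated

    crystals ⇌ product, rate k1*(cs1 - [product]) while solid is left; crystals form when [product] > cs1 (cs1 = 0.97 mM, k1 = 0.219 s⁻¹)
    starting material + fresh carrier → product + spent carrier (k2 = 17.3 M⁻¹ s⁻¹)
    spent carrier + salt in the second phase ⇌ fresh carrier + spent salt in the second phase (K3 = 24.9, k3 = 178 M⁻¹ s⁻¹)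
    spent carrier + capture agent → trapped intermediate (k4 = 5.92 M⁻¹ s⁻¹)

The carrier starts as spent carrier. In the first instants it meets a fork: the salt turns it fresh with half-life 0.205 s, the capture agent traps it with half-life 3.9 min. Regeneration is faster, so one pass ends trapped with a chance of 0.0874%. Fresh carrier then turns starting material into product and goes spent again, with half-life 0.067 min.

In the middle, each pass costs one salt. At conversion x, the reacted fraction of starting material, salt stands at ε − x of that charge, with ε = 0.950. Because passing is quicker than trapping, I balance the two working forms: spent over fresh is r ≈ g/(ε − x). Here g, 0.0444, averages an early ratio, 0.0486, and the late one from step three's way back, 0.0402. Summing trapping per product, with capture agent held at its charge, gives the bill B, the carrier trapped by conversion x: B = b ln[ε(1 − x)/(ε − x)]. The bill constant b, 0.152 mM, is carrier trapped per unit of that logarithm, and it contains no carrier charge.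

Towards the end, salt is the limiting reagent, capping product at 95.0%. But B reaches the 100 µM charged at x = 90.2%, so I expect the flask to stop lower.

For 20 min I take the mid-run state at x = 0.5: the bill is 0.00821 mM, r is 0.0986, and fresh carrier is 0.0835 mM. Starting material then decays as pseudo-first-order, giving 82.4%. No step takes product, and step one moves it only between solution and crystals, so I give Tuesday's and Sunday's the same figure. Saturday's lowers r to 0.0317, towards a ceiling of 87.5% with the whole charge fresh, 5.1 percentage points above my figure, so I choose it.

The forecast, holding that “crystallisation only moves material between product and crystals”, gives 79%, Saturday's and 79%.

The flask gives 79.4%, 3 points below my figure; Saturday's gains 5.7 points, and after Tuesday's it stands at 79.4%.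

At 20 min this flask is not at rest: starting material stands at 20.6% and fresh carrier at 52.0%. The bill at its conversion is 34.5% of the carrier, and 33.6% stands trapped. In the neighbour charged with 0.040 mM of spent carrier, converted to 50.1%, the bill is 20.6% of its charge, and 21.4% stands trapped. After 200 min this flask has fresh carrier at 0%, trapped intermediate at >99.9% of the carrier, and product and crystals at 91.0%, 12 points above their value at 20 min.

The constants stand for no real mixture, and the outcome is calculated.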